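**Strategy.** The route rests on disconnecting the diaryl ether bond between the ring A phenol oxygen and C4 of ring B (the phthalide ring), which leaves a depside. The key step is a dehydrogenative phenol coupling that closes the seven-membered dioxepinone in one operation. Ring B is oxidised through its free 7-OH, which stands para to C4–H, the only unsubstituted ring B carbon (C6 and C7a are blocked), and the ring A 2-OH adds at C4; no halogen is needed. The precursor is the ester of 3-formyl-2-hydroxy-4-methoxy-6-methylbenzoic acid with the 5-OH of a 5,7-dihydroxy-6-methylphthalide whose lactol is held as an (R)-configured (S)-1-phenylethyl acetal. The aldehyde deactivates ring A and is reduced afterwards.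

Key step: step 9

Assumption: the lactol carbon is a hemiacetal centre that can epimerise through the open formyl-acid form in protic, acidic or basic media, so it is carried as a configurationally stable (R)-acetal and freed only in the last step under neutral aprotic conditions; the target should be kept cold, dry and neutral.

Locants: ring A is numbered as the benzoate (C1 bears the carboxyl carbon); ring B is numbered as the phthalide (C1 lactone carbonyl, C3 lactol carbon, C4–C7 benzo carbons).

Step 1
Reactants: 1 2-hydroxy-4-methoxy-6-methylbenzoic acid (everninic acid)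
Product: 2 benzyl 2-hydroxy-4-methoxy-6-methylbenzoate
Conditions: BnBr, KHCO3, DMF, rt
Reagents that add atoms: benzyl bromide BrCc1ccccc1
Why: Chemoselective SN2 O-alkylation of the carboxylate, since KHCO3 ionises the acid but not the hydrogen-bonded 2-OH; the ester also blocks the easy decarboxylation of this orsellinic-type acid.

Step 2
Reactants: 2 benzyl 2-hydroxy-4-methoxy-6-methylbenzoate
Product: 4 benzyl 3-formyl-2-hydroxy-4-methoxy-6-methylbenzoate, via benzylic alcohol 3 (not isolated)
Conditions: MgCl2, Et3N, (CH2O)n, MeCN, reflux
Reagents that add atoms: paraformaldehyde (as formaldehyde) C=O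
Why: Casnati–Skattebøl ortho-formylation, in which the magnesium phenoxide delivers formaldehyde only to C3, the single free position ortho to the hydroxyl, and the benzylic alkoxide 3 is oxidised in the flask by hydride transfer to a second formaldehyde.

Step 3
Reactants: 4 benzyl 3-formyl-2-hydroxy-4-methoxy-6-methylbenzoate
Product: 5 3-formyl-2-hydroxy-4-methoxy-6-methylbenzoic acid
Conditions: H2 (1 atm), 10% Pd/C, EtOAc, rt, stopped after one equivalent of H2
Reagents that add atoms: none
Why: Hydrogenolysis of the benzyl ester should be faster than reduction of the hydrogen-bonded salicylaldehyde carbonyl when the uptake is limited to one equivalent.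

Step 4
Reactants: 6 methyl 2,4-dihydroxy-3,6-dimethylbenzoate
Product: 7 methyl 2,4-diacetoxy-3,6-dimethylbenzoate
Conditions: Ac2O, pyridine, DMAP (cat.), 50 °C
Reagents that add atoms: acetic anhydride CC(=O)OC(C)=O
Why: DMAP-catalysed acetylation of both phenols; the acetates deactivate the ring so that the next step brominates a methyl group and not the nucleus.

Step 5
Reactants: 7 methyl 2,4-diacetoxy-3,6-dimethylbenzoate
Product: 9 methyl 2,4-diacetoxy-6-(dibromomethyl)-3-methylbenzoate, via monobromide 8 (not isolated)
Conditions: NBS (2.2 equiv), AIBN (cat.), PhCF3, reflux, hν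
Reagents that add atoms: N-bromosuccinimide O=C1CCC(=O)N1Br
Why: Wohl–Ziegler benzylic bromination; the 6-methyl (one free neighbour, ortho to the ester) should react twice, while the 3-methyl is shielded between two acetoxy groups.

Step 6
Reactants: 9 methyl 2,4-diacetoxy-6-(dibromomethyl)-3-methylbenzoate
Product: 11 rac-3,5,7-trihydroxy-6-methylphthalide, via aldehyde 10 (not isolated)
Conditions: AgNO3, acetone–H2O, rt; filter; then 2 M HCl, dioxane, 60 °C
Reagents that add atoms: water O
Why: Silver-assisted hydrolysis of the benzal bromide gives aldehyde 10, and acid hydrolysis of the acetates and of the ortho-formyl ester (assisted by the neighbouring aldehyde) closes the hydroxyphthalide; the lactol carbon forms racemic and is still labile at this stage.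

Step 7
Reactants: 11 rac-3,5,7-trihydroxy-6-methylphthalide
Product: 12 (3R)-5,7-dihydroxy-6-methyl-3-[(1S)-1-phenylethoxy]phthalide
Conditions: (S)-1-phenylethanol (3 equiv), pyridinium p-toluenesulfonate (cat.), toluene, 4 Å MS, 60 °C; separation of the C3 epimers
Reagents that add atoms: (S)-1-phenylethanol C[C@H](O)c1ccccc1
Why: Acid-catalysed acetalisation of the lactol (pseudo-ester formation) under thermodynamic control should give both C3 epimers; the (3R,1'S) epimer is isolated by crystallisation or chromatography, which sets the C3 stereocentre by separation of diastereomers (assignment to be secured crystallographically), and the (3S) epimer is re-equilibrated under the same conditions.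

Step 8
Reactants: 5 3-formyl-2-hydroxy-4-methoxy-6-methylbenzoic acid; 12 (3R)-5,7-dihydroxy-6-methyl-3-[(1S)-1-phenylethoxy]phthalide
Product: 13 depside (3R)-7-hydroxy-6-methyl-1-oxo-3-[(1S)-1-phenylethoxy]-1,3-dihydro-2-benzofuran-5-yl 3-formyl-2-hydroxy-4-methoxy-6-methylbenzoate
Conditions: DCC, DMAP (cat.), CH2Cl2, 0 °C to rt
Reagents that add atoms: none
Why: Carbodiimide (Steglich-type) esterification; only the 5-OH of 12 is nucleophilic, since the 7-OH is hydrogen-bonded to the lactone carbonyl and flanked by the methyl group, and the 2-OH of acid 5 is locked between two carbonyls.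

Step 9
Reactants: 13 depside
Product: 15 stictic acid (R)-[(1S)-1-phenylethyl] acetal (depsidone aldehyde), via quinol aryl ether dienone 14 (not isolated)
Conditions: PhI(OCOCF3)2 (1.05 equiv, slow addition), NaHCO3 (solid), (CF3)2CHOH–CH2Cl2, −20 °C, 2 mM
Reagents that add atoms: none
Why: Ligand exchange of the ring B 7-OH at PhI(OCOCF3)2 gives an aryloxy(phenyl)iodine trifluoroacetate (trivalent iodine) that loses PhI in (CF3)2CHOH to a ring B phenoxonium ion with its positive charge at C4, the carbon para to the oxygen, where the ring A 2-OH adds to give dienone 14, which tautomerises to phenol 15. The closest known reaction type is the oxidative phenol coupling in its C–O mode, the laboratory form of the biosynthetic depside-to-depsidone coupling. The seven-membered dioxepinone ring is closed in the ionic mode, by attack of the tethered oxygen on the cationic sp2 carbon C4 inside ring B; the transient stereocentre at C4 is erased on aromatisation and the (3R)-acetal is not touched. Chemoselectivity between the two phenols is needed: the ring A hydroxyl lies between the aldehyde and ester carbonyls and is the harder one to oxidise, so it should act as the nucleophile, while on ring B C6 and C7a are substituted and C4 is the only open site. Regioselectivity is fixed by the ester tether, which reaches C4 and no other ring B carbon; high dilution and slow addition of one equivalent of oxidant should limit intermolecular coupling and further oxidation of the p-aryloxyphenol product.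

Step 10
Reactants: 15 stictic acid (R)-[(1S)-1-phenylethyl] acetal
Product: 16 cryptostictic acid (R)-[(1S)-1-phenylethyl] acetal
Conditions: NaBH4, THF–MeOH, −40 °C; aqueous work-up
Reagents that add atoms: none
Why: Chemoselective borohydride reduction of the aryl aldehyde at low temperature should be far faster than attack on the aryl ester, the lactone or the acetal; the acetal stereocentre is not involved.

Step 11
Reactants: 16 cryptostictic acid (R)-[(1S)-1-phenylethyl] acetal
Product: 17 (R)-cryptostictic acid (CNP0367167.1)
Conditions: H2 (1 atm), Pd(OH)2/C, EtOAc, 0 °C to rt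
Reagents that add atoms: none
Why: Hydrogenolysis of the benzylic C–O bond of the auxiliary (as for a benzyl glycoside) frees the hemiacetal without breaking either C–O bond at the lactol carbon, so the (R) configuration is retained; neutral aprotic conditions avoid ring-chain epimerisation.

**Compound list**

1 | 2-hydroxy-4-methoxy-6-methylbenzoic acid (everninic acid) | COc1cc(C)c(C(=O)O)c(O)c1 | starting material
2 | benzyl 2-hydroxy-4-methoxy-6-methylbenzoate | COc1cc(C)c(C(=O)OCc2ccccc2)c(O)c1 | intermediate
3 | benzyl 2-hydroxy-3-(hydroxymethyl)-4-methoxy-6-methylbenzoate (magnesium salt in the flask, not isolated) | COc1cc(C)c(C(=O)OCc2ccccc2)c(O)c1CO | intermediate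
4 | benzyl 3-formyl-2-hydroxy-4-methoxy-6-methylbenzoate | COc1cc(C)c(C(=O)OCc2ccccc2)c(O)c1C=O | intermediate
5 | 3-formyl-2-hydroxy-4-methoxy-6-methylbenzoic acid | COc1cc(C)c(C(=O)O)c(O)c1C=O | intermediate
6 | methyl 2,4-dihydroxy-3,6-dimethylbenzoate | COC(=O)c1c(C)cc(O)c(C)c1O | starting material
7 | methyl 2,4-diacetoxy-3,6-dimethylbenzoate | COC(=O)c1c(C)cc(OC(C)=O)c(C)c1OC(C)=O | intermediate
8 | methyl 2,4-diacetoxy-6-(bromomethyl)-3-methylbenzoate (not isolated) | COC(=O)c1c(CBr)cc(OC(C)=O)c(C)c1OC(C)=O | intermediate
9 | methyl 2,4-diacetoxy-6-(dibromomethyl)-3-methylbenzoate | COC(=O)c1c(C(Br)Br)cc(OC(C)=O)c(C)c1OC(C)=O | intermediate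
10 | methyl 2,4-diacetoxy-6-formyl-3-methylbenzoate (not isolated) | COC(=O)c1c(C=O)cc(OC(C)=O)c(C)c1OC(C)=O | intermediate
11 | rac-3,5,7-trihydroxy-6-methylphthalide (3,5,7-trihydroxy-6-methyl-2-benzofuran-1(3H)-one) | Cc1c(O)cc2c(c1O)C(=O)OC2O | intermediate
12 | (3R)-5,7-dihydroxy-6-methyl-3-[(1S)-1-phenylethoxy]phthalide | Cc1c(O)cc2c(c1O)C(=O)O[C@H]2O[C@@H](C)c1ccccc1 | intermediate
13 | depside: (3R)-7-hydroxy-6-methyl-1-oxo-3-[(1S)-1-phenylethoxy]-1,3-dihydro-2-benzofuran-5-yl 3-formyl-2-hydroxy-4-methoxy-6-methylbenzoate | COc1cc(C)c(C(=O)Oc2cc3c(c(O)c2C)C(=O)O[C@H]3O[C@@H](C)c4ccccc4)c(O)c1C=O | intermediate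
14 | quinol aryl ether dienone, the 4H-cyclohexa-2,5-dienone tautomer of 15 with sp3 C4 bearing H and the ring A oxygen (not isolated) | COc1cc(C)c2c(c1C=O)OC1C(=C(C)C(=O)C3=C1[C@H](O[C@@H](C)c4ccccc4)OC3=O)OC2=O | intermediate
15 | stictic acid (R)-[(1S)-1-phenylethyl] acetal: depsidone with ring A 4-formyl-3-methoxy-1-methyl and ring B 8-hydroxy-9-methyl fused to the γ-lactone whose (R) lactol carbon carries the (1S)-1-phenylethoxy group | COc1cc(C)c2c(c1C=O)Oc1c(c(C)c(O)c3c1[C@H](O[C@@H](C)c4ccccc4)OC3=O)OC2=O | intermediate
16 | cryptostictic acid (R)-[(1S)-1-phenylethyl] acetal: as 15 with CH2OH in place of the ring A formyl group | COc1cc(C)c2c(c1CO)Oc1c(c(C)c(O)c3c1[C@H](O[C@@H](C)c4ccccc4)OC3=O)OC2=O | intermediate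
17 | (R)-cryptostictic acid (CNP0367167.1): depsidone with ring A 4-hydroxymethyl-3-methoxy-1-methyl and ring B 8-hydroxy-9-methyl fused to the (R)-hydroxy-γ-lactone | COc1cc(C)c2c(c1CO)Oc1c(c(C)c(O)c3c1[C@H](O)OC3=O)OC2=O | target

**Step count.** Total: 11 steps. Longest linear sequence: 8 steps (steps 4 to 11, from compound 6).

**Steps most likely to fail**

Step 9. The product is a p-aryloxyphenol and may be oxidised further; the ring A ipso carbon C1 may attack C4 instead of the oxygen, giving a spiro-lactone; intermolecular coupling may compete. The fallback sets out from 12 and uses a halide instead of C–H oxidation. Bromination with NBS in MeCN at −20 °C should go to C4, the only free ring position, giving (3R)-4-bromo-5,7-dihydroxy-6-methyl-3-[(1S)-1-phenylethoxy]phthalide F1. Esterification with 5 (DCC, DMAP cat., CH2Cl2) gives the bromo depside F2. An intramolecular Ullmann ether synthesis (CuI, N,N-dimethylglycine, Cs2CO3, dioxane, 90 °C, kept as mild as possible to suppress Smiles-type aryl migration) closes the same O–C4 bond and returns to the route at 15.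

Step 11. Hydrogenolysis may cut the wrong benzylic C–O bond (ring A CH2–OH or the lactol carbon), or the freed lactol may be over-reduced through its open aldehyde form. The fallback sets out from 16 and replaces reductive release by resolution and enzymatic release. Hydrolysis with aqueous CF3CO2H in THF gives racemic cryptostictic acid F3. An acylative dynamic kinetic resolution of the equilibrating lactol (isobutyric anhydride, iPr2NEt, a chiral isothiourea acyl-transfer catalyst such as benzotetramisole, enantiomer chosen on a model hydroxyphthalide, CHCl3, 0 °C) should give the (R)-acyl acetal, with the primary alcohol also acylated, as bis-isobutyrate F4. Alcoholysis with immobilised Candida antarctica lipase B and n-butanol in dry MTBE removes both esters by acyl–oxygen cleavage, with retention at the lactol carbon, and returns to the route at 17.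

Step 7. Acid may ionise the benzylic alcohol, which would lead to C-alkylation of the electron-rich ring B at C4 and erosion of the auxiliary's configuration; the epimers may also separate poorly. The fallback sets out from 9 and forms the acetal without Brønsted acid while the phenols are still acetylated. Heating 9 in toluene at 110 °C should cyclise it, with loss of bromomethane, to rac-5,7-diacetoxy-3-bromo-6-methylphthalide F5. Substitution with (S)-1-phenylethanol and Ag2CO3 in CH2Cl2 at rt, followed by separation of the epimers, gives (3R)-5,7-diacetoxy-6-methyl-3-[(1S)-1-phenylethoxy]phthalide F6. NH3 in MeOH at 0 °C removes the two phenolic acetates and returns to the route at 12.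

**Further compounds**

F1 | step 9 | (3R)-4-bromo-5,7-dihydroxy-6-methyl-3-[(1S)-1-phenylethoxy]phthalide | Cc1c(O)c(Br)c2c(c1O)C(=O)O[C@H]2O[C@@H](C)c1ccccc1
F2 | step 9 | bromo depside: (3R)-4-bromo-7-hydroxy-6-methyl-1-oxo-3-[(1S)-1-phenylethoxy]-1,3-dihydro-2-benzofuran-5-yl 3-formyl-2-hydroxy-4-methoxy-6-methylbenzoate | COc1cc(C)c(C(=O)Oc2c(Br)c3c(c(O)c2C)C(=O)O[C@H]3O[C@@H](C)c4ccccc4)c(O)c1C=O
F3 | step 11 | racemic cryptostictic acid | COc1cc(C)c2c(c1CO)Oc1c(c(C)c(O)c3c1C(O)OC3=O)OC2=O
F4 | step 11 | (R)-cryptostictic acid bis-isobutyrate (lactol O-isobutyrate and ring A CH2O-isobutyrate) | COc1cc(C)c2c(c1COC(=O)C(C)C)Oc1c(c(C)c(O)c3c1[C@H](OC(=O)C(C)C)OC3=O)OC2=O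
F5 | step 7 | rac-5,7-diacetoxy-3-bromo-6-methylphthalide | CC(=O)Oc1cc2c(c(OC(C)=O)c1C)C(=O)OC2Br
F6 | step 7 | (3R)-5,7-diacetoxy-6-methyl-3-[(1S)-1-phenylethoxy]phthalide | CC(=O)Oc1cc2c(c(OC(C)=O)c1C)C(=O)O[C@H]2O[C@@H](C)c1ccccc1
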